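**Retrosynthetic overview**

1. Ring C (the 4-hydroxy-2-pyranone) is closed last, by acylketene lactonisation of a β-keto-dioxinone made from the ring B arylacetic acid and 2,2,6-trimethyl-1,3-dioxin-4-one; global O-demethylation ends the route.
2. The arylacetic acid comes from a ring B aryl bromide by Pd-catalysed coupling with a zinc ester enolate (C–Br to C–CH2CO2R).
3. Feature: ring A carries the aroyl group on C1, propyl on C2 and oxygen on C4 and C6. This is the pattern of a 5-aroyl-4-methoxy-6-propyl-2-pyranone whose O–C(=O) bridge is exchanged for the two carbons of 1,1-dimethoxyethene, so ring A is cut at C2–C3 and C4–C5 and the tetra-ortho-substituted diaryl ketone exists before the ring does.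
4. The pyranone comes from an aroyl(butanoyl)methane and malonyl dichloride; the diketone comes from acetylation of 1-bromo-3,5-dimethoxybenzene and Claisen condensation with ethyl butanoate.
5. Ring order: ring B (bought), 2-pyranone (step 3), ring A (step 5), ring C (step 9).

Key step: step 5

Remark: ring B carries bromine, not a carbon side chain, through the cycloaddition, because bromine is inert to AlCl3, NaH, HCl and heat and is converted to the CH2CO2R unit in one Pd-catalysed step. The target has no stereocentre; the bridged intermediate of step 5 and the carbinols of the fallbacks are racemic. The zinc reagent of step 6 and LiN(i-Pr)2 are used as purchased solutions.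

**Route**

Step 1
Reactants: 1 1-bromo-3,5-dimethoxybenzene; 2 acetyl chloride
Product: 3 1-(2-bromo-4,6-dimethoxyphenyl)ethan-1-one
Conditions: AlCl3 (1.2 equiv), CH2Cl2, 0 °C
Reagents that add atoms: none
Why: Friedel–Crafts acylation should occur at C2, which is para to one methoxy group and ortho to the other (the site at which this arene is also formylated), while the low temperature keeps AlCl3 from cleaving the methoxy group ortho to the new ketone.

Step 2
Reactants: 3 1-(2-bromo-4,6-dimethoxyphenyl)ethan-1-one; 4 ethyl butanoate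
Product: 5 1-(2-bromo-4,6-dimethoxyphenyl)hexane-1,3-dione
Conditions: NaH (2.5 equiv), 4 (3 equiv), THF, reflux; aq. HCl work-up
Reagents that add atoms: none
Why: Crossed Claisen condensation in which the sodium enolate of the methyl ketone is acylated by the ester and deprotonation of the resulting 1,3-diketone drives the equilibrium, the aryl bromide and the shielded aryl carbonyl being inert to the enolate.

Step 3
Reactants: 5 1-(2-bromo-4,6-dimethoxyphenyl)hexane-1,3-dione; 6 malonyl dichloride
Product: 7 5-(2-bromo-4,6-dimethoxybenzoyl)-4-hydroxy-6-propyl-2H-pyran-2-one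
Conditions: 6 (1.5 equiv), CHCl3, rt → 60 °C
Reagents that add atoms: none
Why: Pyranone annulation of a β-diketone with malonyl dichloride, in which the enolised diketone is C-acylated at its central carbon and the second acyl chloride is captured by an enol oxygen, which should be that of the unhindered butanoyl group (the aroyl carbonyl is flanked by Br and OMe), so that propyl ends up on C6 and the aroyl group on C5.

Step 4
Reactants: 7 5-(2-bromo-4,6-dimethoxybenzoyl)-4-hydroxy-6-propyl-2H-pyran-2-one
Product: 8 5-(2-bromo-4,6-dimethoxybenzoyl)-4-methoxy-6-propyl-2H-pyran-2-one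
Conditions: Me2SO4, K2CO3, acetone, reflux
Reagents that add atoms: dimethyl sulfate, COS(=O)(=O)OC
Why: O-Alkylation of the vinylogous acid with dimethyl sulfate and carbonate base, which for 4-hydroxy-2-pyranones gives the 4-methoxy-2-pyranone in preference to the 2-methoxy-4-pyranone isomer.

Step 5
Reactants: 8 5-(2-bromo-4,6-dimethoxybenzoyl)-4-methoxy-6-propyl-2H-pyran-2-one; 9 1,1-dimethoxyethene
Product: 12 (2-bromo-4,6-dimethoxyphenyl)(2,4-dimethoxy-6-propylphenyl)methanone, via bridged lactone adduct 10 (not isolated), via dimethoxycyclohexadiene 11 (not isolated)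
Conditions: 9 (8 equiv), toluene, sealed tube, 130 °C; then TsOH (cat.), rt
Reagents that add atoms: none
Why: The electron-rich CH2 of 9 adds to C6 of 8 (β-carbon of the aroyl enone and δ-terminus of the dienyl lactone) and C3, the α-carbon of the β-methoxy enoate, closes on the resulting dimethoxycarbenium carbon, an asynchronous inverse-electron-demand (4+2) cycloaddition that gives bridged lactone 10. Retro-(4+2) extrusion of CO2 then gives diene 11 and 1,2-elimination of methanol aromatises it to 12; the closest known reaction type is the Diels–Alder/CO2-extrusion arene synthesis from acceptor-substituted 2-pyranones (coumalates, 3-acyl-2-pyranones) and ketene acetals. Ring A is closed by an intermolecular (4+2) annulation that forms its C2–C3 and C4–C5 bonds (pyranone C6 to CH2 and pyranone C3 to the acetal carbon), its six carbons being pyranone C3–C6 plus the two carbons of 9. No stereocentre remains, because the two bridgehead centres of racemic 10 are lost on aromatisation. The step needs regioselectivity (CH2 to C6, not C3) and chemoselectivity for the diene over the ketone; the donor–acceptor polarisation of the diene (electrophilic C6, nucleophilic C3) matches that of 9, and the 2,6-disubstituted aroyl carbonyl is too shielded for carbonyl addition. The pyranone 4-OMe becomes the C6 oxygen and the acetal carbon the C4 oxygen of ring A, so the tetra-ortho-substituted ketone never has to be made by acylation of a finished arene.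

Step 6
Reactants: 12 (2-bromo-4,6-dimethoxyphenyl)(2,4-dimethoxy-6-propylphenyl)methanone; 13 (2-tert-butoxy-2-oxoethyl)zinc chloride
Product: 14 tert-butyl [2-(2,4-dimethoxy-6-propylbenzoyl)-3,5-dimethoxyphenyl]acetate
Conditions: Pd(dba)2 (5 mol%; dba = dibenzylideneacetone), P(t-Bu)3 (10 mol%), THF, rt → 50 °C
Reagents that add atoms: none
Why: Palladium-catalysed α-arylation of a zinc ester enolate (Reformatsky reagent) by oxidative addition, transmetalation and reductive elimination, in which the weakly basic zinc enolate should leave the shielded ketone untouched and the ortho carbonyl activates the C–Br bond.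

Step 7
Reactants: 14 tert-butyl [2-(2,4-dimethoxy-6-propylbenzoyl)-3,5-dimethoxyphenyl]acetate
Product: 15 [2-(2,4-dimethoxy-6-propylbenzoyl)-3,5-dimethoxyphenyl]acetic acid
Conditions: CF3CO2H, CH2Cl2, 0 °C → rt
Reagents that add atoms: none
Why: Acid-promoted cleavage of the tert-butyl ester by loss of isobutene, under which the aryl methyl ethers and the ketone are stable.

Step 8
Reactants: 15 [2-(2,4-dimethoxy-6-propylbenzoyl)-3,5-dimethoxyphenyl]acetic acid; 16 2,2,6-trimethyl-4H-1,3-dioxin-4-one
Product: 19 6-{3-[2-(2,4-dimethoxy-6-propylbenzoyl)-3,5-dimethoxyphenyl]-2-oxopropyl}-2,2-dimethyl-4H-1,3-dioxin-4-one, via acyl imidazolide 17 (not isolated), via lithium dienolate 18 (not isolated)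
Conditions: 15, 1,1′-carbonyldiimidazole, THF, rt; added to 18 [16 (2.5 equiv), LiN(i-Pr)2 (2.5 equiv), THF, −78 °C], −78 → −40 °C; aq. HCl quench
Reagents that add atoms: none
Why: Claisen-type C-acylation at the γ-carbon of the lithium dienolate of the dioxinone by the acyl imidazolide, with excess dienolate taking up the acidic proton of the product and the shielded diaryl ketone remaining inert at low temperature.

Step 9
Reactants: 19 6-{3-[2-(2,4-dimethoxy-6-propylbenzoyl)-3,5-dimethoxyphenyl]-2-oxopropyl}-2,2-dimethyl-4H-1,3-dioxin-4-one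
Product: 21 6-{[2-(2,4-dimethoxy-6-propylbenzoyl)-3,5-dimethoxyphenyl]methyl}-4-hydroxy-2H-pyran-2-one, via acylketene 20 (not isolated)
Conditions: toluene, 110 °C
Reagents that add atoms: none
Why: Thermal retro-(4+2) loss of acetone from the dioxinone gives an acylketene that is trapped by the enol oxygen of the neighbouring ketone in a six-membered lactonisation to give the 4-hydroxy-2-pyranone of ring C.

Step 10
Reactants: 21 6-{[2-(2,4-dimethoxy-6-propylbenzoyl)-3,5-dimethoxyphenyl]methyl}-4-hydroxy-2H-pyran-2-one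
Product: 22 6-{[2-(2,4-dihydroxy-6-propylbenzoyl)-3,5-dihydroxyphenyl]methyl}-4-hydroxy-2H-pyran-2-one (CNP0306954.0)
Conditions: BBr3 (12 equiv), CH2Cl2, −78 °C → rt; aqueous work-up
Reagents that add atoms: none
Why: BBr3 cleavage of the four aryl methyl ethers (Lewis acid complexation, then bromide attack on methyl), the two ethers ortho to the ketone being assisted by chelation and the excess reagent at room temperature taking the two para ethers, while the hydroxypyranone and the ketone should survive.

**Compound list**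

1 | 1-bromo-3,5-dimethoxybenzene | COc1cc(Br)cc(OC)c1 | starting material
2 | acetyl chloride | CC(=O)Cl | starting material
3 | 1-(2-bromo-4,6-dimethoxyphenyl)ethan-1-one | CC(=O)c1c(Br)cc(OC)cc1OC | intermediate
4 | ethyl butanoate | CCCC(=O)OCC | starting material
5 | 1-(2-bromo-4,6-dimethoxyphenyl)hexane-1,3-dione | CCCC(=O)CC(=O)c1c(Br)cc(OC)cc1OC | intermediate
6 | malonyl dichloride | O=C(Cl)CC(=O)Cl | starting material
7 | 5-(2-bromo-4,6-dimethoxybenzoyl)-4-hydroxy-6-propyl-2H-pyran-2-one | CCCc1oc(=O)cc(O)c1C(=O)c1c(Br)cc(OC)cc1OC | intermediate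
8 | 5-(2-bromo-4,6-dimethoxybenzoyl)-4-methoxy-6-propyl-2H-pyran-2-one | CCCc1oc(=O)cc(OC)c1C(=O)c1c(Br)cc(OC)cc1OC | intermediate
9 | 1,1-dimethoxyethene | C=C(OC)OC | starting material
10 | 6-(2-bromo-4,6-dimethoxybenzoyl)-5,8,8-trimethoxy-1-propyl-2-oxabicyclo[2.2.2]oct-5-en-3-one (racemic) | CCCC12OC(=O)C(C(OC)(OC)C1)C(OC)=C2C(=O)c1c(Br)cc(OC)cc1OC | intermediate
11 | (2-bromo-4,6-dimethoxyphenyl)(4,4,6-trimethoxy-2-propylcyclohexa-1,5-dien-1-yl)methanone | CCCC1=C(C(=O)c2c(Br)cc(OC)cc2OC)C(OC)=CC(OC)(OC)C1 | intermediate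
12 | (2-bromo-4,6-dimethoxyphenyl)(2,4-dimethoxy-6-propylphenyl)methanone | CCCc1cc(OC)cc(OC)c1C(=O)c1c(Br)cc(OC)cc1OC | intermediate
13 | (2-tert-butoxy-2-oxoethyl)zinc chloride | CC(C)(C)OC(=O)C[Zn]Cl | starting material
14 | tert-butyl [2-(2,4-dimethoxy-6-propylbenzoyl)-3,5-dimethoxyphenyl]acetate | CCCc1cc(OC)cc(OC)c1C(=O)c1c(OC)cc(OC)cc1CC(=O)OC(C)(C)C | intermediate
15 | [2-(2,4-dimethoxy-6-propylbenzoyl)-3,5-dimethoxyphenyl]acetic acid | CCCc1cc(OC)cc(OC)c1C(=O)c1c(OC)cc(OC)cc1CC(=O)O | intermediate
16 | 2,2,6-trimethyl-4H-1,3-dioxin-4-one | CC1=CC(=O)OC(C)(C)O1 | starting material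
17 | 1-{[2-(2,4-dimethoxy-6-propylbenzoyl)-3,5-dimethoxyphenyl]acetyl}-1H-imidazole | CCCc1cc(OC)cc(OC)c1C(=O)c1c(OC)cc(OC)cc1CC(=O)n1ccnc1 | intermediate
18 | lithium 2,2-dimethyl-6-methylidene-6H-1,3-dioxin-4-olate | [Li+].[O-]C1=CC(=C)OC(C)(C)O1 | intermediate
19 | 6-{3-[2-(2,4-dimethoxy-6-propylbenzoyl)-3,5-dimethoxyphenyl]-2-oxopropyl}-2,2-dimethyl-4H-1,3-dioxin-4-one | CCCc1cc(OC)cc(OC)c1C(=O)c1c(OC)cc(OC)cc1CC(=O)CC1=CC(=O)OC(C)(C)O1 | intermediate
20 | 6-[2-(2,4-dimethoxy-6-propylbenzoyl)-3,5-dimethoxyphenyl]hex-1-ene-1,3,5-trione | CCCc1cc(OC)cc(OC)c1C(=O)c1c(OC)cc(OC)cc1CC(=O)CC(=O)C=C=O | intermediate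
21 | 6-{[2-(2,4-dimethoxy-6-propylbenzoyl)-3,5-dimethoxyphenyl]methyl}-4-hydroxy-2H-pyran-2-one | CCCc1cc(OC)cc(OC)c1C(=O)c1c(OC)cc(OC)cc1Cc1cc(O)cc(=O)o1 | intermediate
22 | 6-{[2-(2,4-dihydroxy-6-propylbenzoyl)-3,5-dihydroxyphenyl]methyl}-4-hydroxy-2H-pyran-2-one | CCCc1cc(O)cc(O)c1C(=O)c1c(O)cc(O)cc1Cc1cc(O)cc(=O)o1 | target

**Step count**

Total steps: 10. Longest linear sequence: 10 steps (1 to 22); compounds 2, 4, 6, 9, 13 and 16 are purchased.

**Steps most likely to fail**

Step 5. The 4-methoxy donor and the twist of the aroyl carbonyl out of conjugation may lower the electron demand of the diene so far that cycloaddition is slower than thermal polymerisation of the ketene acetal. This 4-donor, 5-aroyl, 6-alkyl pattern has not been examined. Reversible addition across the aroyl enone (hetero-(4+2) mode) or incomplete loss of methanol may also divert material. The fallback sets out from 1 and comes back at 12.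
- Vilsmeier–Haack formylation of 1 (POCl3, DMF) should give 2-bromo-4,6-dimethoxybenzaldehyde F1.
- Kumada coupling of 1 with n-PrMgCl (NiCl2(dppp) cat., dppp = 1,3-bis(diphenylphosphino)propane) should give 1,3-dimethoxy-5-propylbenzene F2.
- N-Bromosuccinimide in MeCN should brominate F2 ortho to propyl and para to methoxy to give 2-bromo-1,5-dimethoxy-3-propylbenzene F3.
- Bromine–lithium exchange (n-BuLi, THF, −78 °C) gives (2,4-dimethoxy-6-propylphenyl)lithium F4, which should add to F1 to give (2-bromo-4,6-dimethoxyphenyl)(2,4-dimethoxy-6-propylphenyl)methanol F5.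
- Dess–Martin oxidation of F5 gives 12.

Step 3. Ring closure may proceed through the enol oxygen of the aryl ketone and give the 6-aryl-5-butanoyl isomer, or the annulation may stall at an open-chain acylation product. The fallback sets out from 6 and 1 and comes back at 8.
- Transesterification of purchased ethyl 3-oxohexanoate with benzyl alcohol (toluene, reflux, removal of ethanol) gives benzyl 3-oxohexanoate F6.
- F6 has only one ketone oxygen available for closure, and with 6 should give benzyl 4-hydroxy-2-oxo-6-propyl-2H-pyran-5-carboxylate F7.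
- Me2SO4/K2CO3 gives benzyl 4-methoxy-2-oxo-6-propyl-2H-pyran-5-carboxylate F8.
- Hydrogenolysis (H2, Pd/C, EtOAc) gives 4-methoxy-2-oxo-6-propyl-2H-pyran-5-carboxylic acid F9.
- Oxalyl chloride (cat. DMF) gives 4-methoxy-2-oxo-6-propyl-2H-pyran-5-carbonyl chloride F10.
- Friedel–Crafts acylation of 1 with F10 (AlCl3, CH2Cl2, 0 °C), at the same ring position as in step 1, gives 8.

Step 8. Proton transfer from the acidic benzylic CH2 of the acyl imidazolide to the dienolate may outrun C-acylation, and the enolate of the product may close onto the diaryl ketone in an aldol reaction. The fallback avoids basic enolates, sets out from 15 and comes back at 19.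
- BH3·THF (0 °C) reduces the acid to 2-[2-(2,4-dimethoxy-6-propylbenzoyl)-3,5-dimethoxyphenyl]ethan-1-ol F11.
- Dess–Martin oxidation gives [2-(2,4-dimethoxy-6-propylbenzoyl)-3,5-dimethoxyphenyl]acetaldehyde F12.
- 16 is converted (LiN(i-Pr)2, Me3SiCl, THF, −78 °C) into [(2,2-dimethyl-6-methylidene-6H-1,3-dioxin-4-yl)oxy]trimethylsilane F13.
- Vinylogous Mukaiyama aldol addition of F13 to F12 (BF3·OEt2, CH2Cl2, −78 °C) gives 6-{3-[2-(2,4-dimethoxy-6-propylbenzoyl)-3,5-dimethoxyphenyl]-2-hydroxypropyl}-2,2-dimethyl-4H-1,3-dioxin-4-one F14.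
- Dess–Martin oxidation of F14 gives 19.

Further compounds
F1 | step 5 | 2-bromo-4,6-dimethoxybenzaldehyde | O=Cc1c(Br)cc(OC)cc1OC
F2 | step 5 | 1,3-dimethoxy-5-propylbenzene | CCCc1cc(OC)cc(OC)c1
F3 | step 5 | 2-bromo-1,5-dimethoxy-3-propylbenzene | CCCc1cc(OC)cc(OC)c1Br
F4 | step 5 | (2,4-dimethoxy-6-propylphenyl)lithium | [Li]c1c(CCC)cc(OC)cc1OC
F5 | step 5 | (2-bromo-4,6-dimethoxyphenyl)(2,4-dimethoxy-6-propylphenyl)methanol (racemic) | CCCc1cc(OC)cc(OC)c1C(O)c1c(Br)cc(OC)cc1OC
F6 | step 3 | benzyl 3-oxohexanoate | CCCC(=O)CC(=O)OCc1ccccc1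
F7 | step 3 | benzyl 4-hydroxy-2-oxo-6-propyl-2H-pyran-5-carboxylate | CCCc1oc(=O)cc(O)c1C(=O)OCc1ccccc1
F8 | step 3 | benzyl 4-methoxy-2-oxo-6-propyl-2H-pyran-5-carboxylate | CCCc1oc(=O)cc(OC)c1C(=O)OCc1ccccc1
F9 | step 3 | 4-methoxy-2-oxo-6-propyl-2H-pyran-5-carboxylic acid | CCCc1oc(=O)cc(OC)c1C(=O)O
F10 | step 3 | 4-methoxy-2-oxo-6-propyl-2H-pyran-5-carbonyl chloride | CCCc1oc(=O)cc(OC)c1C(=O)Cl
F11 | step 8 | 2-[2-(2,4-dimethoxy-6-propylbenzoyl)-3,5-dimethoxyphenyl]ethan-1-ol | CCCc1cc(OC)cc(OC)c1C(=O)c1c(OC)cc(OC)cc1CCO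
F12 | step 8 | [2-(2,4-dimethoxy-6-propylbenzoyl)-3,5-dimethoxyphenyl]acetaldehyde | CCCc1cc(OC)cc(OC)c1C(=O)c1c(OC)cc(OC)cc1CC=O
F13 | step 8 | [(2,2-dimethyl-6-methylidene-6H-1,3-dioxin-4-yl)oxy]trimethylsilane | C=C1C=C(O[Si](C)(C)C)OC(C)(C)O1
F14 | step 8 | 6-{3-[2-(2,4-dimethoxy-6-propylbenzoyl)-3,5-dimethoxyphenyl]-2-hydroxypropyl}-2,2-dimethyl-4H-1,3-dioxin-4-one (racemic) | CCCc1cc(OC)cc(OC)c1C(=O)c1c(OC)cc(OC)cc1CC(O)CC1=CC(=O)OC(C)(C)O1
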